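No rate constant was given, so I had to read the constants from the blue run, whose charges stand among the recipes below with its readings.

| flask | starting material | coupling partner | protic impurity | temperature | remark | time |
|---|---|---|---|---|---|---|
| blue | 0.055 M | 0.035 M | 0.015 M | −20 °C | run made earlier |  |
| north-west | 0.15 M | 0.0120 M | 0.0150 M | −20 °C |  | 4.0 min |
| east | 0.030 M | 0.0200 M | 0.0150 M | −20 °C |  | 4.0 min |
| west | 0.050 M | 0.0120 M | 0.0150 M | −20 °C |  | 4.0 min |
| north | 0.15 M | 0.0350 M | 0.0500 M | 0 °C |  | 4.0 min |
| south-east | 0.050 M | 0.0350 M | 0.0150 M | −20 °C |  | 4.0 min |

blue run (percent of the starting material charged)

| time / s | product / % | starting material / % |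
|---|---|---|
| 10.0 | 19.8 | 29.0 |
| 15.0 | 24.6 | 19.9 |
| 40.0 | 38.6 | 10.9 |
| 80.0 | 54.9 | 6.2 |

(each reading ± 1 percentage point)

- the analysis behind the earlier runs scatters by 1 percentage point, standard deviation
- candidate steps: starting material + coupling partner <-> intermediate A; starting material -> product; starting material <-> intermediate B; starting material + protic impurity -> quenched substrate
- the earlier runs do not show what temperature does; that part of a forecast is a guess
- no earlier run changes the charge of protic impurity; that part of a forecast is a guess

1. the flasks by amount of product, in percent of the starting material charged, highest first, at 4.0 min (north-west / east / west / north / south-east)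
2. the amount of product, in percent of the starting material charged of the flask you put first, at 4.0 min
3. the amount of product, in percent of the starting material charged of the flask you put last, at 4.0 min

South-east is nearly the blue run: it has the same coupling partner and protic impurity at −20 °C, and 0.050 M of starting material against 0.055 M. The concentration that sets the order of the product rate is [starting material], the free form, so I divided the product gained from 15.0 s to 80.0 s by the trapezoid area under the starting material readings:

k(product) = 0.0417 s⁻¹

The candidate steps offer two ways back to starting material, from intermediate A and from intermediate B, and I did not try to separate them. As a working assumption I treated these three as one pool that empties with a single pseudo-first-order constant, the drain constant. My first value came from the last two starting material readings: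

drain = 0.0141 s⁻¹

Adding the product still to come after 80.0 s gave:

product at 4.0 min = 54.9% + k(product) × 6.2% / drain × (fraction drained) = 71.3%

The weak link was that drain value, which leans on a reading of 6.2% with a scatter of 1 percentage point. I reforged it from the product readings instead. On the same assumption the drain constant, the constant at which the pool empties, is also the decay of the product slope, so I compared the slopes of the last two intervals:

drain = 0.00978 s⁻¹

product at 4.0 min = 75.8%

Among the flasks at −20 °C, south-east carries the most coupling partner, so I put it last at 75.8%. North's temperature and impurity charge stayed a guess.

The forecast gave north-west > west > south-east > north > east, with 87% first and 56% last, and south-east at 68 below my figure, holding that “yield is set by impurity loss”.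

The simulation gives north > north-west > west > east > south-east, with 86.8% first and 75.5% last.

    starting material + coupling partner ⇌ intermediate A (K = 57.0 M⁻¹, k = 0.350 M⁻¹ s⁻¹, Ea = 43.0 kJ mol⁻¹, ΔH = −27.0 kJ mol⁻¹)
    starting material → product (k = 0.0390 s⁻¹, Ea = 73.0 kJ mol⁻¹)
    starting material ⇌ intermediate B (K = 1.90, k = 0.100 s⁻¹, Ea = 60.0 kJ mol⁻¹, ΔH = −7.00 kJ mol⁻¹)
    starting material + protic impurity → quenched substrate (k = 0.550 M⁻¹ s⁻¹, Ea = 36.0 kJ mol⁻¹)
    (constants at −20 °C)

South-east stands at 75.5% against my 75.8%. The free share read from blue, drain over k(product), is 23.5%, so if the one-pool assumption held, a flask's pool would be its starting material divided by that share. For south-east at 4.00 min this gives 6.38%, and the table holds 12.2%. For the neighbour charged with 0.014 M of coupling partner it gives 5.49%, and the table holds 7.35%. Intermediate A stands at 7.31% in south-east and 3.03% in that neighbour, whose product reaches 79.7%.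

Readings and results are simulated with made-up constants, and the scatter is random.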